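**Strategy**

Labels: in each cyclohexane C1 is the quaternary carbon (CH3 and acyl carbon C9), C2–C4 are methylenes, C5 is the alkylidene carbon, C6 the carbinol, C7H–C8H2 the exocyclic chain; the second half takes primes. The linker C5=C7–C8–C8′–C7′=C5′, with C6 and C8 cis on both alkenes, becomes a cycloocta-1,5-diene ring once a C6–C6′ bond is added. The plan is thus to join two molecules of a 2-alkylbuta-1,3-diene (chain C4–C1, C9 as acetal) in one iron-catalysed [4+4] cyclodimerisation, which forms C8–C8′ and C6–C6′ and holds both trisubstituted alkenes Z in an eight-membered template. Later scission of C6–C6′ gives two (Z)-enals that close the cyclohexanes by C1–C6 aldol reaction.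

Key step: step 3

Remark on the chemistry: the target SMILES describes a meso compound (ring centres 1R,2S in one half and 1S,2R in the other, hydroxyl cis to the acyl group in each ring); it is achiral, so "single enantiomer" is read as this single meso diastereomer and no absolute stereocontrol is needed.

**Route**

Step 1
Reactants: 1 2-methylpent-4-enal (racemic)
Product: 2 5,5-dimethoxy-4-methylpent-1-ene
Conditions: HC(OMe)3, MeOH, p-TsOH (cat.), rt
Reagents that add atoms: trimethyl orthoformate, COC(OC)OC
Why: Acid-catalysed acetalisation, driven by the orthoester, masks the enolisable aldehyde for the organometallic steps; the α-centre stays racemic, which is harmless because it is enolised in step 7.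

Step 2
Reactants: 2 5,5-dimethoxy-4-methylpent-1-ene; 3 chloroprene (2-chlorobuta-1,3-diene)
Product: 5 2-(5,5-dimethoxy-4-methylpentyl)buta-1,3-diene, via alkylborane 4 (not isolated)
Conditions: 9-BBN, THF, 0 °C → rt; then 3 (3 equiv), Pd(OAc)2/SPhos (cat.), aq K3PO4, THF, 40 °C
Reagents that add atoms: none
Why: Anti-Markovnikov hydroboration of the terminal alkene followed by B-alkyl Suzuki–Miyaura coupling with the alkenyl chloride (the electron-rich biarylphosphine allows C–Cl oxidative addition) should attach the chain at C2 of the diene in one flask, the acetal being inert to borane and base.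

Step 3
Reactants: 5 2-(5,5-dimethoxy-4-methylpentyl)buta-1,3-diene (two molecules)
Product: 6 (1Z,5Z)-1,6-bis(5,5-dimethoxy-4-methylpentyl)cycloocta-1,5-diene
Conditions: [(MePI)FeCl2]2 (MePI = 2-[1-(2,6-dimethylphenylimino)ethyl]pyridine, 2 mol % Fe), MeMgCl (4 mol %), neat 5, 23 °C
Reagents that add atoms: none
Why: Reduction of the iron(II) precatalyst by MeMgCl should give an iminopyridine–iron(0) species that binds two molecules of 5; oxidative coupling joins the unsubstituted termini (C8–C8′) to a bis(allyl)iron intermediate, and C–C reductive elimination between the substituted allyl termini (C6–C6′) releases 6, a formal [4+4] cycloaddition. The closest known reaction is the iminopyridine–iron (or Ni(0)/phosphite) cyclodimerisation of isoprene and myrcene to 1,6-disubstituted cycloocta-1,5-dienes, and 5 is a myrcene analogue whose remote acetal should not bind the metal. The eight-membered ring closes by reductive elimination from the ferracycle, and both ring alkenes come out cis. No stereocentre is formed: the Z geometry of C5=C7 and C5′=C7′ (C6 cis to C8) is dictated by the medium ring, which cannot hold a trans alkene, and the two remote CHMe centres stay as an inconsequential mixture. The step needs [4+4] over [4+2] and head-to-head (1,6) over head-to-tail (1,5) coupling; both are set by the ligand, whose 2,6-dimethylphenyl ketimine favours coupling at the less hindered termini, and the single 2-alkyl substituent of 5 leaves C8 unhindered.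

Step 4
Reactants: 6 (1Z,5Z)-1,6-bis(5,5-dimethoxy-4-methylpentyl)cycloocta-1,5-diene
Product: 8 (2Z,6Z)-2,7-bis(5,5-dimethoxy-4-methylpentyl)cycloocta-2,6-dien-1-one, via dienol 7 (not isolated)
Conditions: SeO2 (0.3 equiv), t-BuOOH (2 equiv), CH2Cl2, 0 °C → rt, stopped near half conversion; then DMP, NaHCO3, CH2Cl2, 0 °C
Reagents that add atoms: selenium dioxide (oxygen carrier), O=[Se]=O; tert-butyl hydroperoxide (terminal oxidant), CC(C)(C)OO
Why: Riley allylic hydroxylation (ene reaction, then [2,3]-shift) should go α to the more substituted alkene carbon and, for a ring alkene, at the ring methylene C6 without moving the alkene, and Dess–Martin oxidation then converges alcohol and any enone to 8; partial conversion limits attack on the second, equivalent alkene, and recovered 6 is recycled.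

Step 5
Reactants: 8 (2Z,6Z)-2,7-bis(5,5-dimethoxy-4-methylpentyl)cycloocta-2,6-dien-1-one
Product: 9 (2Z,6Z)-8-hydroxy-2,7-bis(5,5-dimethoxy-4-methylpentyl)cycloocta-2,6-dien-1-one
Conditions: KHMDS, THF, −78 °C; then 2-(phenylsulfonyl)-3-phenyloxaziridine, −78 °C; aq NH4Cl
Reagents that add atoms: 2-(phenylsulfonyl)-3-phenyloxaziridine (Davis reagent), O=S(=O)(c1ccccc1)N1OC1c1ccccc1
Why: Kinetic deprotonation of the dienone at its only α′-methylene (C6′, also allylic) and Davis oxidation of the potassium enolate should place the second oxygen regiospecifically next to the first; the new carbinol centre forms as a mixture and is destroyed in step 7.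

Step 6
Reactants: 9 (2Z,6Z)-8-hydroxy-2,7-bis(5,5-dimethoxy-4-methylpentyl)cycloocta-2,6-dien-1-one
Product: 11 5,5′-[(1Z,5Z)-7,8-dihydroxycycloocta-1,5-diene-1,6-diyl]bis(2-methylpentanal), via diol bis-acetal 10 (not isolated)
Conditions: NaBH4, CeCl3·7H2O, MeOH, −40 °C; then THF/1 M aq HCl (4:1), rt
Reagents that add atoms: water, O
Why: Luche 1,2-reduction of the enone gives the 1,2-diol (either relative configuration serves), and mild aqueous acid then hydrolyses the dimethyl acetals at a stage where no acid-sensitive (Z)-enal is yet present.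

Step 7
Reactants: 11 5,5′-[(1Z,5Z)-7,8-dihydroxycycloocta-1,5-diene-1,6-diyl]bis(2-methylpentanal)
Product: 13 meso bis(β-hydroxy aldehyde) (1R,2S,3Z / 1′S,2′R,3′Z; OH cis to CHO in each ring), via tetra-aldehyde 12 (not isolated)
Conditions: NaIO4, THF/pH 7 buffer, 0 °C; extraction; then DL-proline (30 mol %), CH2Cl2 (high dilution), rt; silica gel, then preparative HPLC on a chiral stationary phase
Reagents that add atoms: none
Why: Periodate glycol cleavage cuts C6–C6′ under neutral conditions to the (Z,Z)-dienedial, and racemic proline then converts each α-branched aldehyde into its enamine, which adds to the neighbouring enal carbonyl (6-enolexo intramolecular aldol reaction); attack on the s-trans enal, whose Z substituent forces the new C6–O bond axial, through a hydrogen-bonded closed transition state should place CHO cis to OH in each ring, while the two rings close independently, so the meso and the C2-symmetric diastereomers are expected in equal amounts and the meso isomer 13 is taken by chromatography on the chiral phase, which sorts by the handedness of each ring.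

Step 8
Reactants: 13 meso bis(β-hydroxy aldehyde)
Product: 14 bis(triethylsilyl) ether of 13
Conditions: TESOTf, 2,6-lutidine, CH2Cl2, −78 → 0 °C
Reagents that add atoms: triethylsilyl trifluoromethanesulfonate, CC[Si](CC)(CC)OS(=O)(=O)C(F)(F)F
Why: Silylation of the hindered secondary allylic alcohols with the silyl triflate protects them and blocks retro-aldol cleavage before the organometallic step; the α-quaternary aldehydes cannot enolise.

Step 9
Reactants: 14 bis(triethylsilyl) ether of 13; 15 allylmagnesium bromide
Product: 16 bis(homoallylic alcohol) (mixture at the two new carbinol centres)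
Conditions: 15 (4 equiv), THF/Et2O, −78 °C; aq NH4Cl
Reagents that add atoms: none
Why: Grignard 1,2-addition of the allyl reagent to the non-enolisable neopentyl-type aldehydes should be clean; the new carbinol centres form as a mixture and are removed by the oxidation in step 11.

Step 10
Reactants: 16 bis(homoallylic alcohol); 17 2-methylbut-2-ene
Product: 18 bis(prenyl carbinol) (mixture at the carbinol centres)
Conditions: Grubbs second-generation catalyst (10 mol %), 17/CH2Cl2 (1:1), 40 °C, sealed tube
Reagents that add atoms: none
Why: Olefin cross-metathesis of each terminal allyl group with excess 2-methylbut-2-ene should convert it into a prenyl group; the trisubstituted ring alkylidenes are inert to the ruthenium carbene and the excess partner suppresses ring closure between the two arms.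

Step 11
Reactants: 18 bis(prenyl carbinol)
Product: 19 bis(triethylsilyl) ether of the target
Conditions: DMP, NaHCO3, CH2Cl2, 0 °C → rt
Reagents that add atoms: none
Why: Dess–Martin oxidation of the secondary homoallylic alcohols under buffered, non-basic conditions should give the β,γ-unsaturated ketones without moving the alkenes into conjugation, and it removes the carbinol stereocentres.

Step 12
Reactants: 19 bis(triethylsilyl) ether of the target
Product: 20 CNP0297042.2 (meso target)
Conditions: HF·pyridine, pyridine, THF, 0 °C → rt
Reagents that add atoms: none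
Why: Buffered fluoride cleavage of the triethylsilyl ethers is mild enough to leave the retro-aldol-prone β-hydroxy ketones and the skipped enones untouched; all four stereocentres and both Z alkenes are carried unchanged from 13.

**Compound list**

1 | 2-methylpent-4-enal (racemic) | C=CCC(C)C=O | starting material
2 | 5,5-dimethoxy-4-methylpent-1-ene | C=CCC(C)C(OC)OC | intermediate
3 | chloroprene (2-chlorobuta-1,3-diene) | C=CC(Cl)=C | starting material
4 | 9-(5,5-dimethoxy-4-methylpentyl)-9-borabicyclo[3.3.1]nonane | COC(OC)C(C)CCCB1C2CCCC1CCC2 | intermediate (not isolated)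
5 | 2-(5,5-dimethoxy-4-methylpentyl)buta-1,3-diene | C=CC(=C)CCCC(C)C(OC)OC | intermediate
6 | (1Z,5Z)-1,6-bis(5,5-dimethoxy-4-methylpentyl)cycloocta-1,5-diene (mixture at the two CHMe centres) | COC(OC)C(C)CCC/C1=C/CC/C=C(/CCCC(C)C(OC)OC)CC1 | intermediate
7 | (2Z,6Z)-2,7-bis(5,5-dimethoxy-4-methylpentyl)cycloocta-2,6-dien-1-ol | COC(OC)C(C)CCC/C1=C/CC/C=C(/CCCC(C)C(OC)OC)CC1O | intermediate (not isolated)
8 | (2Z,6Z)-2,7-bis(5,5-dimethoxy-4-methylpentyl)cycloocta-2,6-dien-1-one | COC(OC)C(C)CCC/C1=C/CC/C=C(/CCCC(C)C(OC)OC)CC1=O | intermediate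
9 | (2Z,6Z)-8-hydroxy-2,7-bis(5,5-dimethoxy-4-methylpentyl)cycloocta-2,6-dien-1-one | COC(OC)C(C)CCC/C1=C/CC/C=C(/CCCC(C)C(OC)OC)C(O)C1=O | intermediate
10 | (3Z,7Z)-3,8-bis(5,5-dimethoxy-4-methylpentyl)cycloocta-3,7-diene-1,2-diol | COC(OC)C(C)CCC/C1=C/CC/C=C(/CCCC(C)C(OC)OC)C(O)C1O | intermediate (not isolated)
11 | 5,5′-[(1Z,5Z)-7,8-dihydroxycycloocta-1,5-diene-1,6-diyl]bis(2-methylpentanal) | O=CC(C)CCC/C1=C/CC/C=C(/CCCC(C)C=O)C(O)C1O | intermediate
12 | (2Z,6Z)-2,7-bis(4-methyl-5-oxopentyl)octa-2,6-dienedial | O=CC(C)CCC/C(C=O)=C/CC/C=C(/CCCC(C)C=O)C=O | intermediate (not isolated)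
13 | meso-(1R,2S,3Z)-2-hydroxy-3-[(4Z)-4-[(2R,3S)-3-formyl-2-hydroxy-3-methylcyclohexylidene]butylidene]-1-methylcyclohexane-1-carbaldehyde (OH cis to CHO in both rings) | O=C[C@]1(C)CCC/C(=C/CC/C=C2/CCC[C@](C)(C=O)[C@@H]2O)[C@@H]1O | intermediate
14 | bis(triethylsilyl) ether of 13 (ring stereocentres and alkenes as in 13) | O=C[C@]1(C)CCC/C(=C/CC/C=C2/CCC[C@](C)(C=O)[C@@H]2O[Si](CC)(CC)CC)[C@@H]1O[Si](CC)(CC)CC | intermediate
15 | allylmagnesium bromide | C=CC[Mg]Br | starting material
16 | bis(1-hydroxybut-3-enyl) compound from 14 (each CHO now CH(OH)CH2CH=CH2; ring centres as in 13; carbinol centres mixed) | C=CCC(O)[C@]1(C)CCC/C(=C/CC/C=C2/CCC[C@](C)(C(O)CC=C)[C@@H]2O[Si](CC)(CC)CC)[C@@H]1O[Si](CC)(CC)CC | intermediate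
17 | 2-methylbut-2-ene | CC=C(C)C | starting material
18 | bis(1-hydroxy-4-methylpent-3-enyl) compound (each side chain CH(OH)CH2CH=CMe2; ring centres as in 13; carbinol centres mixed) | CC(C)=CCC(O)[C@]1(C)CCC/C(=C/CC/C=C2/CCC[C@](C)(C(O)CC=C(C)C)[C@@H]2O[Si](CC)(CC)CC)[C@@H]1O[Si](CC)(CC)CC | intermediate
19 | bis(triethylsilyl) ether of the target (1R,2S,3Z / 1′S,2′R,3′Z) | CC(C)=CCC(=O)[C@]1(C)CCC/C(=C/CC/C=C2/CCC[C@](C)(C(=O)CC=C(C)C)[C@@H]2O[Si](CC)(CC)CC)[C@@H]1O[Si](CC)(CC)CC | intermediate
20 | 1-[(1R,2S,3Z)-2-hydroxy-3-[(4Z)-4-[(2R,3S)-2-hydroxy-3-methyl-3-(4-methylpent-3-enoyl)cyclohexylidene]butylidene]-1-methylcyclohexyl]-4-methylpent-3-en-1-one (meso; CNP0297042.2) | CC(C)=CCC(=O)[C@]1(C)CCC/C(=C/CC/C=C2/CCC[C@](C)(C(=O)CC=C(C)C)[C@@H]2O)[C@@H]1O | target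

**Count and risks**

Total: 12 steps. Longest linear sequence: 12 steps (1 → 20).

Most likely to fail, first: step 4. The ene oxidation may take hydrogen from the side-chain methylene next to the ring (C4) instead of the ring methylene C6, and may also attack the second alkene, so that little mono-ring-oxidised material forms. The fallback changes the selectivity principle and sets out from 6. Dye-sensitised photo-oxygenation (O2, tetraphenylporphyrin, hν) is a singlet-oxygen ene reaction whose cis effect takes hydrogen from the doubly substituted side of the alkene and so spares the side chain. It should give the secondary allylic hydroperoxide F1 (oxygen on C7, alkene moved to C5=C6), dehydrated in the same flask with Ac2O/pyridine (Kornblum–DeLaMare) to the transposed dienone F2. Weitz–Scheffer epoxidation (H2O2, NaOH, MeOH) gives the epoxy ketone F3. Wharton transposition (N2H4·H2O, cat. AcOH, MeOH) through the epoxy hydrazone F4 puts the oxygen on C6 and restores C5=C7. The fallback comes back at 7, which is oxidised with DMP to 8 as in step 4.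

Second: step 7. The two ring closures do not communicate, so heterochiral and homochiral pairing are equally likely and the meso isomer may prove hard to separate from its diastereomer; the amine may also erode the Z-enal geometry. The fallback replaces statistical pairing by catalyst control and sets out from 12. L-proline is used to about half conversion and the monocyclised hydroxy trialdehyde F5 (one ring closed, one enantiomeric series) is isolated; it differs in polarity from unreacted 12 (recycled) and from doubly cyclised material. The second ring is then closed with D-proline, which imposes the opposite sense whatever the sense of the first, and the fallback comes back at 13.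

Third: step 3. The acetal-bearing diene may give head-to-tail (1,5) cyclodimer or [4+2] adducts beside 6, or traces of palladium, phosphine or peroxide from step 2 may deactivate the low-valent iron. The fallback builds the same ring by a sigmatropic route and sets out from 4 (made from 2 as in step 2). Commercial cis-cyclobutane-1,2-dicarboxylic acid with MeLi gives cis-1,2-diacetylcyclobutane F6. Kinetic enolisation at the methyl groups (KHMDS, PhNTf2, −78 °C) gives the bis(enol triflate) F7. Twofold B-alkyl Suzuki coupling with 4 (PdCl2(dppf), K3PO4) gives cis-1,2-bis(7,7-dimethoxy-6-methylhept-1-en-2-yl)cyclobutane F8. Its Cope rearrangement (toluene, 110 °C, boat transition state) can only deliver the 1,6-disubstituted (1Z,5Z)-diene, so the fallback comes back at 6.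

Further compounds
F1 | step 4 | (2Z,5Z)-2,5-bis(5,5-dimethoxy-4-methylpentyl)cycloocta-2,5-dien-1-yl hydroperoxide | OOC1CC/C=C(/CCCC(C)C(OC)OC)C/C=C1/CCCC(C)C(OC)OC
F2 | step 4 | (2Z,5Z)-2,5-bis(5,5-dimethoxy-4-methylpentyl)cycloocta-2,5-dien-1-one | O=C1CC/C=C(/CCCC(C)C(OC)OC)C/C=C1/CCCC(C)C(OC)OC
F3 | step 4 | (5Z)-1,6-bis(5,5-dimethoxy-4-methylpentyl)-9-oxabicyclo[6.1.0]non-5-en-2-one | O=C1CC/C=C(/CCCC(C)C(OC)OC)CC2OC12CCCC(C)C(OC)OC
F4 | step 4 | hydrazone of F3 | NN=C1CC/C=C(/CCCC(C)C(OC)OC)CC2OC12CCCC(C)C(OC)OC
F5 | step 7 | (2Z,6Z)-6-[(2S,3R)-3-formyl-2-hydroxy-3-methylcyclohexylidene]-2-(4-methyl-5-oxopentyl)hex-2-enal (monocyclised; OH cis to CHO) | O=C[C@]1(C)CCC/C(=C/CC/C=C(/CCCC(C)C=O)C=O)[C@@H]1O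
F6 | step 3 | cis-1,2-diacetylcyclobutane | CC(=O)[C@@H]1CC[C@@H]1C(C)=O
F7 | step 3 | cis-cyclobutane-1,2-diylbis(ethene-1,1-diyl) bis(trifluoromethanesulfonate) | C=C(OS(=O)(=O)C(F)(F)F)[C@@H]1CC[C@@H]1C(=C)OS(=O)(=O)C(F)(F)F
F8 | step 3 | cis-1,2-bis(7,7-dimethoxy-6-methylhept-1-en-2-yl)cyclobutane | C=C(CCCC(C)C(OC)OC)[C@@H]1CC[C@@H]1C(=C)CCCC(C)C(OC)OC
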